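The data are calculated from invented constants.

West held 0.400 J for each Z charged, and I reckoned from that ratio. Z is the substrate, G the catalyst, X the product.

| flask | Z | J | G | L | remark | time |
|---|---|---|---|---|---|---|
| midnight | 0.50 M | 0.050 M | 4 mM | 47 mM | run made earlier |  |
| spring | 0.50 M | 0.050 M | 26 mM | 47 mM | run made earlier |  |
| autumn | 0.31 M | 0.050 M | 10 mM | 47 mM | run made earlier |  |
| west | 0.50 M | 0.200 M | 5.0 mM | 47 mM |  | 30 min |
| south-east | 0.50 M | 0.0150 M | 10 mM | 30 mM |  | 30 min |
| south | 0.15 M | 0.0800 M | 10 mM | 47 mM |  | 30 min |
| north-east | 0.15 M | 0.0500 M | 30 mM | 47 mM |  | 30 min |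
| east | 0.50 M | 0.0500 M | 10 mM | 47 mM |  | 30 min |
| south-west | 0.50 M | 0.0120 M | 30 mM | 30 mM |  | 30 min |

| run | time / min | X / % |
|---|---|---|
| midnight | 1.33 | 1.1 |
| midnight | 4.00 | 2.2 |
| midnight | 8.00 | 4.7 |
| midnight | 10.0 | 6.5 |
| midnight | 15.0 | 8.6 |
| spring | 3.00 | 13.5 |
| spring | 6.00 | 24.3 |
| spring | 10.0 | 36.6 |
| spring | 12.0 | 42.5 |
| spring | 15.0 | 49.1 |
| autumn | 1.33 | 2.4 |
| autumn | 4.00 | 6.5 |
| autumn | 8.00 | 11.7 |
| autumn | 10.0 | 14.6 |
| autumn | 15.0 | 20.4 |

(standard deviation of a reading: 0.5 percentage points)

* the flasks by amount of X, in percent of the Z charged, highest first, at 30 min (west / south-east / south / north-east / east / south-west)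
* the same order at 2.0 h (west / south-east / south / north-east / east / south-west)
* the amount of X, in percent of the Z charged of the flask you put first, at 30 min
* the amount of X, in percent of the Z charged of the flask you put last, at 30 min

- what was read earlier has a scatter of 0.5 percentage points, one standard deviation
- no earlier run changes the charge of J; that part of a forecast is a guess
- no earlier run changes the charge of L; that part of a forecast is a guess

No run varied J, so my first step was a guess: each J takes one Z away from X, early in the run. For west 0.600 is the free share, one minus J charged per Z charged. The readings offered one weak hint. Against the whole charge, the constant I read from the spring run fell from 0.0483 /min at the first reading to 0.0450 /min at the last. Against its free share of 0.900, it went from 0.0542 /min to 0.0526 /min.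

I then built a ladder, fastest first. J's take stood on the top rung, by guess. Below it, X was the free share times the way done, with a first-order constant scaled to the G charged. I treated L as neutral, which was also a guess.

30 mM of G, from spring: constant 0.0607 /min, half-time 11.4 min, way done 0.838

10 mM of G, from autumn: constant 0.0186 /min, half-time 37.3 min, way done 0.427

5.0 mM of G, from midnight: constant 0.00837 /min, half-time 82.8 min, way done 0.222

Free shares: south-west 0.976, south-east 0.970, east 0.900, north-east 0.667, west 0.600, south 0.467

By my reckoning, at 30 min the flasks with 30 mM of G were past their half-time, and the flasks with 10 mM were short of theirs. My west was short of its half-time too. My south-west came to 81.8% and my west to 13.3%. My order ran south-west, north-east, south-east, east, south, west. At 2.0 h my west too was past its half-time, and my order ran south-west, south-east, east, north-east, south, west.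

The forecast differed from my reckoning. It gave north-east > south-west > east > south-east > south > west at 30 min and north-east > south-west > east > south-east > south > west at 2.0 h, with 76% first and 19% last, and it said “The effects of J and L are unknown, and I assume they are neutral”. Its 76% is what a first-order curve to completion through the last spring reading gives.

The flasks gave south-west > north-east > south-east > east > south > west at 30.0 min, from 87.9% down to 14.0%, and south-west > south-east > east > north-east > south > west at 2.0 h.

    G + L ⇌ Q, settled at all times (K = 29.0 /M)
    Z + J → D (k = 6.90 /M/min)
    Z + G → G + X (k = 4.00 /M/min)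

West, with its free share of 0.600, held 55.7% of the Z charged as X and 40.0% as D at 300 min. A neighbour of west charged with 0.12 M of Z had 1.67 equiv of J, so its free share was −0.667, below zero. In that neighbour Z, not J, was the limiting reagent. At 30.0 min the neighbour had 0% of its Z and 41% of its J left, with 99.0% of the Z charged in D and 0.955% in X.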